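A direct plan would build the 1,4-benzodioxane by a carbene ring expansion: the metal-bound aryl carbene released from N-sulfonylhydrazone A2 would attack an acetal oxygen of racemic 4-methoxy-2-methyl-1,3-benzodioxole A1, and a [1,2]-Stevens shift of the oxonium ylide would give benzodioxane acetate A3.
A2 would come in four steps from p-cresol A4 through syringaldehyde A5; the allyl group would be added last by C–H borylation, allyl cross-coupling and deacetylation.
Weakest step, the ylide ring expansion: it has no precedent for benzodioxoles or donor aryl carbenes, the regiochemistry of O-attack and both stereocenters are decided in a ring-opened zwitterion that may have left the chiral catalyst, and the aryldiazomethane can dimerise instead.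
Second, the run-up to A5: ring bromination, side-chain oxidation and Ullmann methoxylation of A4 only rebuild a cheap commercial aldehyde, and the acetate is put on and taken off solely for the carbene step.
Third, the late allylation: on the finished, stereodefined core the borylation site rests on sterics alone, and the coupling risks allyl-to-propenyl migration.

**Retrosynthetic overview**
Ring A is the benzo ring with 5-OMe and 7-allyl, ring B the 1,4-dioxane ring, ring C the 4-hydroxy-3,5-dimethoxyphenyl ring. Ring B is cut at both C–O bonds, O1–C2 and O4–C3, so the target is the formal [4+2] adduct of an o-quinone (ring A with O1 and O4) and an (E)-propenylphenol (ring C with C2, C3 and the methyl group), the 8–O–4′/7–O–3′ coupling of the presumed biosynthesis.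
Dienophile 3 comes in one stereoretentive Suzuki coupling from bromophenol 1 and (E)-propenylboronate 2; o-quinone 5 comes in one periodate oxidative demethylation from commercial methoxyeugenol 4, which already carries the C7 allyl and C5 methoxy groups.
Ring B closes last, in one catalytic, redox-neutral operation steered by 3,3′-bis(2,4,6-triisopropylphenyl)-1,1′-binaphthalene-2,2′-diyl hydrogen phosphate. The free 4-OH of ring C is the handle of this acid and makes C2 a quinone methide carbon (intermediate 6), so C3 is set by the catalyst and C2 is funnelled to the trans isomer 7.
Nothing is protected, no carbene is needed, the allyl group is never installed on the core and no commercial arene is rebuilt; the risk sits in the enantiocontrol of the one key step.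

Key step: step 3

Assumption: the sense of induction of the phosphoric acid in step 3 cannot be predicted with certainty and is to be established on the first run.

Step 1
Reactants: 1 4-bromo-2,6-dimethoxyphenol; 2 4,4,5,5-tetramethyl-2-[(E)-prop-1-en-1-yl]-1,3,2-dioxaborolane ((E)-prop-1-enylboronic acid pinacol ester)
Product: 3 (E)-2,6-dimethoxy-4-(prop-1-en-1-yl)phenol
Conditions: Pd(OAc)2 (2 mol %), SPhos (2-dicyclohexylphosphino-2′,6′-dimethoxybiphenyl, 4 mol %), K3PO4 (3 equiv), 1,4-dioxane/H2O (5:1), 80 °C; aq. NH4Cl
Reagents that add atoms: none
Why: Stereoretentive Suzuki–Miyaura coupling should attach the propenyl group to ring C with the E geometry fixed by the boronate, and the electron-rich biarylphosphine allows oxidative addition of the unprotected, electron-rich bromophenol.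

Step 2
Reactants: 4 4-allyl-2,6-dimethoxyphenol (methoxyeugenol)
Product: 5 3-methoxy-5-(prop-2-en-1-yl)cyclohexa-3,5-diene-1,2-dione (5-allyl-3-methoxy-1,2-benzoquinone)
Conditions: NaIO4 (1.2 equiv), AcOH/H2O (3:1), 0 °C, 10 min; cold CH2Cl2 extraction, Na2SO4, solution kept at or below 0 °C and used at once
Reagents that add atoms: sodium periodate, [Na+].[O-]I(=O)(=O)=O; water, O (the new carbonyl oxygen comes from the periodate–water pool)
Why: Periodate oxidative demethylation of a 2-methoxyphenol (Adler oxidation) should proceed through the aryl periodate ester and an o-quinone hemiketal that loses methanol, the symmetric substrate can give only one quinone, and periodate alone leaves the isolated allyl double bond untouched.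

Step 3
Reactants: 3 (E)-2,6-dimethoxy-4-(prop-1-en-1-yl)phenol; 5 3-methoxy-5-(prop-2-en-1-yl)cyclohexa-3,5-diene-1,2-dione
Product: 7 4-[(2R,3R)-7-allyl-5-methoxy-3-methyl-2,3-dihydro-1,4-benzodioxin-2-yl]-2,6-dimethoxyphenol, via p-quinone methide 6 (not isolated)
Conditions: 3,3′-bis(2,4,6-triisopropylphenyl)-1,1′-binaphthalene-2,2′-diyl hydrogen phosphate (10 mol %, enantiomer as required for (2R,3R)-7), 5 (1.3 equiv), toluene/CH2Cl2, −40 → −20 °C, dark, Ar
Reagents that add atoms: none
Why: Proposed new method: the phosphoric acid should hold both partners by hydrogen bonds, its P=O accepting the 4-OH of 3 and its P–OH donating to the more basic C1 carbonyl of 5 (a doubly vinylogous ester through the 3-OMe group), so that the nucleophilic β-carbon of the propenyl group attacks the quinone oxygen on C2 (next to C–OMe), ring A aromatises and a proton relay leaves the p-quinone methide 6, the same 8–O–4′ bond as in the presumed biosynthesis. The catechol O–H set free in 6 then adds to the quinone methide carbon in a 6-exo-trig oxa-1,6-addition that closes ring B, so that the overall change is an inverse-electron-demand oxa-Diels–Alder reaction with the quinone as O=C–C=O heterodiene and needs no external oxidant. The closest known reactions are the racemic benzodioxane formation from o-quinones (or catechols and Ag2O) with propenylphenols and the chiral phosphoric acid-catalysed inverse-electron-demand aza-Diels–Alder (Povarov) reactions of isoeugenol-type 4-hydroxypropenylbenzenes, in which the free para-OH is the handle of the catalyst; an enantioselective version with an o-quinone as heterodiene has not been shown. C3 is set by the catalyst in the first C–O bond formation, which selects the face of the alkene at the methyl-bearing carbon; C2 follows from the E geometry of 3 and, because the 4-hydroxyaryl group lets the O1–C2 bond reopen to 6 under the acid, from equilibration to the trans isomer with aryl and methyl both pseudo-equatorial. The step needs O- over C-attack on the quinone, the regiochemistry that puts the methyl-bearing carbon on the oxygen next to C–OMe, and the catalysed over the background pathway: the 3-OMe group blocks one terminus of the carbodiene and polarises the two carbonyl groups, C4 is flanked by the methoxy and allyl groups, and the low temperature holds back the uncatalysed reaction.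

**Compound list**
1 | 4-bromo-2,6-dimethoxyphenol | COc1cc(Br)cc(OC)c1O | starting material
2 | 4,4,5,5-tetramethyl-2-[(E)-prop-1-en-1-yl]-1,3,2-dioxaborolane | C/C=C/B1OC(C)(C)C(C)(C)O1 | starting material
3 | (E)-2,6-dimethoxy-4-(prop-1-en-1-yl)phenol | C/C=C/c1cc(OC)c(O)c(OC)c1 | intermediate
4 | 4-allyl-2,6-dimethoxyphenol (methoxyeugenol) | C=CCc1cc(OC)c(O)c(OC)c1 | starting material
5 | 3-methoxy-5-(prop-2-en-1-yl)cyclohexa-3,5-diene-1,2-dione | C=CCC1=CC(=O)C(=O)C(OC)=C1 | intermediate
6 | 4-{(2R)-2-[4-allyl-2-hydroxy-6-methoxyphenoxy]propylidene}-2,6-dimethoxycyclohexa-2,5-dien-1-one | C=CCc1cc(O)c(O[C@H](C)C=C2C=C(OC)C(=O)C(OC)=C2)c(OC)c1 | intermediate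
7 | 4-[(2R,3R)-7-allyl-5-methoxy-3-methyl-2,3-dihydro-1,4-benzodioxin-2-yl]-2,6-dimethoxyphenol | C=CCc1cc(OC)c2c(c1)O[C@H](c1cc(OC)c(O)c(OC)c1)[C@@H](C)O2 | target

Total step count: 3. Longest linear sequence: 2 steps (4 → 5 → 7, or 1 → 3 → 7).

**Steps most likely to fail**

1. Step 3 (Proposed new method). What may go wrong: loss of enantiofacial control, because an uncatalysed or radical background cycloaddition of the electron-rich pair competes with the acid-bound pathway, together with self-condensation of the quinone. The fallback uses known chemistry and sets out from 3 and 5. They would be combined without the chiral acid (CH2Cl2, 0 °C → rt), the established thermal benzodioxane formation from o-quinones and propenylphenols, to give racemic 4-[(2R*,3R*)-7-allyl-5-methoxy-3-methyl-2,3-dihydro-1,4-benzodioxin-2-yl]-2,6-dimethoxyphenol F1. The enantiomers would be separated by preparative HPLC on cellulose tris(3,5-dimethylphenylcarbamate), and the (2R,3R) enantiomer is 7, where the fallback comes back to the route.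

2. Step 2. What may go wrong: tautomerisation of the allyl-substituted o-quinone to a p-quinone methide (the allylic CH2 is para to a carbonyl group) and self-condensation during the aqueous oxidation and work-up. The fallback sets out from 4, which would be mono-demethylated without oxidation (AlCl3, pyridine, CH2Cl2, reflux; aq. HCl; the aluminium catecholate formed after the first cleavage protects the second methoxy group) to the storable 5-allyl-3-methoxybenzene-1,2-diol F2. F2 would be oxidised only when needed under anhydrous conditions (Ag2O, Na2SO4, dry Et2O, −20 °C, filtration), and the cold filtrate contains 5, where the fallback comes back to the route.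

3. Step 1. What may go wrong: slow oxidative addition of the electron-rich bromophenolate and protodeboronation of the alkenylboronate, which would leave the coupling incomplete. The fallback sets out from 4, whose allyl group would be moved into conjugation by hydride-catalysed alkene isomerisation (RuClH(CO)(PPh3)3, toluene, 80 °C; any Z isomer removed on AgNO3-impregnated silica), and comes back to the route at 3. This fallback makes no new compound (F0), and both halves of the target would then come from one commercial phenol.

**Further compounds**
F1 | step 3 | racemic 4-[(2R*,3R*)-7-allyl-5-methoxy-3-methyl-2,3-dihydro-1,4-benzodioxin-2-yl]-2,6-dimethoxyphenol (1:1 mixture of the two trans enantiomers) | C=CCc1cc(OC)c2c(c1)O[C@H](c1cc(OC)c(O)c(OC)c1)[C@@H](C)O2.C=CCc1cc(OC)c2c(c1)O[C@@H](c1cc(OC)c(O)c(OC)c1)[C@H](C)O2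
F2 | step 2 | 5-allyl-3-methoxybenzene-1,2-diol | C=CCc1cc(O)c(O)c(OC)c1
F0 | step 1 | none | none
A1 | direct plan | 4-methoxy-2-methyl-1,3-benzodioxole (racemic) | COc1cccc2OC(C)Oc12
A2 | direct plan | (E)-N'-(4-acetoxy-3,5-dimethoxybenzylidene)-2-(trifluoromethyl)benzenesulfonohydrazide | CC(=O)Oc1c(OC)cc(/C=N/NS(=O)(=O)c2ccccc2C(F)(F)F)cc1OC
A3 | direct plan | 4-[(2R,3R)-5-methoxy-3-methyl-2,3-dihydro-1,4-benzodioxin-2-yl]-2,6-dimethoxyphenyl acetate | COc1cccc2O[C@H](c3cc(OC)c(OC(C)=O)c(OC)c3)[C@@H](C)Oc12
A4 | direct plan | 4-methylphenol (p-cresol) | Cc1ccc(O)cc1
A5 | direct plan | 4-hydroxy-3,5-dimethoxybenzaldehyde (syringaldehyde) | COc1cc(C=O)cc(OC)c1O
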